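**Plan**

- Retrosynthesis: the C8–C14 bond of ring C is cut first. This leaves a decalin (rings A/B) with an 8-methylene group and a preformed oxocene (ring D) on the C9–C11–C12–C13 chain. Ring D is then cut at C14=C15 (metathesis) and O–C19 (ether), giving (+)-larixol and a C6 dienyl bromide.
- Forward: rings A/B are bought with larixol (C1–C14, both oxygens, 10-CH3, 13-CH3 and the future 8-CH3). Ring D is made by O-alkylation and ring-closing metathesis. Ring C is closed last by a reductive radical 1,7-diene cyclisation.
- Enabling feature: C8 is quaternary and methyl-bearing, C14 is the ring C/ring D junction, and the two are linked through C9–C11–C12–C13. C8=CH2 and the Z-C14=C15 olefin left in ring D by the metathesis therefore form a 1,7-diene. Its hydrogen-atom-initiated 6-exo coupling makes ring C, the 8-CH3 and both new stereocentres at once.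
- Stereochemistry: C5, C6, C9, C10 and C13 come from larixol. The Z-C17=C18 olefin comes from a trans-hydroalumination/iodination. C8 and C14 are relayed from C9, C10 and C13 by substrate control in the key step.
- Helpers: one silyl ether on 6-OH (removed last) and the temporary C14=C15 unsaturation (consumed in the key step).

Key step: step 7

Remark: (+)-larixol from larch oleoresin is taken as a purchasable starting material and its (13S) configuration is assumed from memory; atoms are numbered C1–C10 (decalin), C11–C14 (ring C), C15–C19 (oxocene carbons), and substituent carbons are named by the carbon that bears them (8-CH2/8-CH3, 10-CH3, 13-CH3, 17-CH3).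

**Route**

Step 1
Reactants: 1 but-2-yn-1-ol
Product: 3 (Z)-3-iodobut-2-en-1-ol, via cyclic vinylalanate 2 (not isolated)
Conditions: NaAlH2(OCH2CH2OMe)2, THF, 0 °C to rt; EtOAc; I2, −78 to 0 °C
Reagents that add atoms: iodine, II
Why: hydroxyl-directed trans-hydroalumination of the propargylic alcohol puts Al on C3 in a five-membered alkoxyalanate, and iodinolysis with retention leaves I cis to CH2OH, which fixes the later Z-C17=C18 geometry.

Step 2
Reactants: 3 (Z)-3-iodobut-2-en-1-ol; 4 allyltributylstannane
Product: 5 (2Z)-3-methylhexa-2,5-dien-1-ol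
Conditions: PdCl2(MeCN)2 (cat.), DMF, rt
Reagents that add atoms: none
Why: Migita–Kosugi–Stille coupling of an alkenyl iodide with an allylstannane should proceed with retention of olefin geometry and tolerate the free hydroxyl; the allyl carbons become C16 and C15.

Step 3
Reactants: 5 (2Z)-3-methylhexa-2,5-dien-1-ol
Product: 6 (2Z)-1-bromo-3-methylhexa-2,5-diene
Conditions: CBr4, PPh3, CH2Cl2, −20 to 0 °C; used crude
Reagents that add atoms: carbon tetrabromide, BrC(Br)(Br)Br
Why: Appel bromination of a primary allylic alcohol by SN2 on the alkoxyphosphonium ion should give the bromide without allylic transposition or Z/E change at low temperature.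

Step 4
Reactants: 7 (+)-larixol
Product: 8 6-O-TBS-larixol
Conditions: TBSCl, imidazole, DMAP (cat.), DMF, 50 °C
Reagents that add atoms: tert-butyldimethylsilyl chloride, CC(C)(C)[Si](C)(C)Cl
Why: silylation with a silyl chloride should select the secondary equatorial 6α-hydroxyl, because the tertiary allylic 13-hydroxyl does not react under these conditions.

Step 5
Reactants: 8 6-O-TBS-larixol; 6 (2Z)-1-bromo-3-methylhexa-2,5-diene
Product: 10 6-O-TBS-13-O-[(2Z)-3-methylhexa-2,5-dien-1-yl]larixol, via potassium 13-alkoxide 9 (not isolated)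
Conditions: KH, 18-crown-6 (cat.), THF, 0 °C; then 6, Bu4NI (cat.), 0 °C to rt
Reagents that add atoms: none
Why: Williamson etherification of the tertiary potassium alkoxide with a primary allylic bromide (SN2), as in O-allylation of linalool-type alcohols; the C13–O bond is not broken, so C13 keeps its configuration.

Step 6
Reactants: 10 6-O-TBS-13-O-[(2Z)-3-methylhexa-2,5-dien-1-yl]larixol
Product: 11 oxocene diene (ring D closed: C13(O)(CH3)–C14H=C15H–C16H2–C17(CH3)=C18H–C19H2–O, both ring olefins Z; 8-methylene and 6-OTBS retained)
Conditions: second-generation Grubbs catalyst (10 mol %), 1,4-benzoquinone (20 mol %), CH2Cl2 (2 mM), 40 °C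
Reagents that add atoms: none
Why: ring-closing olefin metathesis between the unhindered terminal vinyl group (initiation site) and the C13 vinyl group; the Z olefin in the tether and the quaternary C13 pre-organise the eight-membered ring, whose new C14=C15 olefin can only be Z.

Step 7
Reactants: 11 oxocene diene
Product: 14 6-O-TBS ether of the target, via C8 tertiary radical 12 (not isolated), via C15 secondary radical 13 (not isolated)
Conditions: Mn(dpm)3 (20 mol %, dpm = dipivaloylmethanate), PhSiH3 (1.2 equiv, slow addition), t-BuOOH (1.5 equiv), i-PrOH/CH2Cl2 (5 mM), 22 °C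
Reagents that add atoms: none
Why: Proposed new method: a manganese hydride transfers a hydrogen atom to the terminal carbon of the 8-methylene group, the only 1,1-disubstituted and least hindered olefin, to give tertiary radical 12; this adds 6-exo-trig to C14 of the strained, allylically oxygenated Z olefin of ring D to give radical 13, which is reduced by a second hydrogen-atom transfer. The closest known reaction types are the radical cyclisations of 1,6-dienes seen under hydrogen-atom-transfer hydrogenation conditions and the iron-mediated reductive olefin coupling onto activated acceptors; a 6-exo closure onto an unactivated 1,2-disubstituted olefin that forms a quaternary–tertiary bond has not been shown. Ring C closes in the 6-exo-trig mode through a chair-like transition state whose tether (C9–C11–C12–C13) is biased by the quaternary C13 and the equatorial C9 side chain. C8 should be set by attack on the α face (new bond equatorial, anti to the axial 10-CH3), which leaves the 8-CH3 axial and β as in cationic and radical closures of labdane 8-methylene precursors; C14 should be set by the same chair, in which the fixed (13S) centre puts 13-CH3 axial and C15 of the ring olefin pseudo-equatorial, so that H-14 is α and ring D is trans-diequatorially fused. The step needs initiation at the 8-methylene in the presence of the trisubstituted C17=C18 olefin and cyclisation faster than direct reduction of 12; the first rests on the faster hydrogen-atom transfer to 1,1-disubstituted olefins with the bulky Mn(dpm)3 and on limiting silane, the second on high dilution and slow silane addition, which keep the metal hydride concentration low while the unimolecular closure (estimated 10^4–10^5 s^-1 with the gem-disubstituted tether) proceeds.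

Step 8
Reactants: 14 6-O-TBS ether of the target
Product: 15 target CNP0179324.1
Conditions: TBAF, THF, 50 °C
Reagents that add atoms: none
Why: fluoride-mediated desilylation of the secondary silyl ether; the tertiary allylic ether of ring D and the trisubstituted olefin are inert to fluoride.

**Compound list**

1 | but-2-yn-1-ol | CC#CCO | starting material
2 | cyclic vinylalanate: sodium 2,2-bis(2-methoxyethoxy)-3-methyl-2,5-dihydro-1,2-oxaaluminol-2-uide | CC1=CCO[Al-]1(OCCOC)OCCOC.[Na+] | intermediate
3 | (Z)-3-iodobut-2-en-1-ol | C/C(I)=C/CO | intermediate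
4 | allyltributylstannane | C=CC[Sn](CCCC)(CCCC)CCCC | starting material
5 | (2Z)-3-methylhexa-2,5-dien-1-ol | C/C(CC=C)=C/CO | intermediate
6 | (2Z)-1-bromo-3-methylhexa-2,5-diene | C/C(CC=C)=C/CBr | intermediate
7 | (+)-larixol: 6α,13-dihydroxy labdane, 13S, with 8-exocyclic methylene and C14=C15 vinyl group; 5α-H, 9α-H, 10β-CH3 | C=C[C@@](C)(O)CC[C@@H]1[C@@]2(C)CCCC(C)(C)[C@@H]2[C@@H](O)CC1=C | starting material
8 | 6-O-TBS-larixol | C=C[C@@](C)(O)CC[C@@H]1[C@@]2(C)CCCC(C)(C)[C@@H]2[C@@H](O[Si](C)(C)C(C)(C)C)CC1=C | intermediate
9 | potassium 13-alkoxide of 8 | C=C[C@@](C)([O-])CC[C@@H]1[C@@]2(C)CCCC(C)(C)[C@@H]2[C@@H](O[Si](C)(C)C(C)(C)C)CC1=C.[K+] | intermediate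
10 | 6-O-TBS-13-O-[(2Z)-3-methylhexa-2,5-dien-1-yl]larixol | C=C[C@@](C)(OC/C=C(/C)CC=C)CC[C@@H]1[C@@]2(C)CCCC(C)(C)[C@@H]2[C@@H](O[Si](C)(C)C(C)(C)C)CC1=C | intermediate
11 | oxocene diene: 6α-TBSO-8-methylene decalin whose C9 carries CH2CH2 to C2 of a (2S,3Z,6Z)-2,6-dimethyl-5,8-dihydro-2H-oxocine (C13 = ring C2) | C/C1=C/CO[C@@](C)(CC[C@@H]2[C@@]3(C)CCCC(C)(C)[C@@H]3[C@@H](O[Si](C)(C)C(C)(C)C)CC2=C)/C=C\C1 | intermediate
12 | C8 tertiary radical of 11 (H added to the 8-methylene carbon) | C/C1=C/CO[C@@](C)(CC[C@@H]2[C@@]3(C)CCCC(C)(C)[C@@H]3[C@@H](O[Si](C)(C)C(C)(C)C)C[C]2C)/C=C\C1 | intermediate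
13 | C15 secondary radical (ring C closed, C8–C14 bond formed) | C/C1=C/CO[C@@]2(C)CC[C@@H]3[C@@]4(C)CCCC(C)(C)[C@@H]4[C@@H](O[Si](C)(C)C(C)(C)C)C[C@@]3(C)[C@@H]2[CH]C1 | intermediate
14 | 6-O-TBS ether of the target | C/C1=C/CO[C@@]2(C)CC[C@@H]3[C@@]4(C)CCCC(C)(C)[C@@H]4[C@@H](O[Si](C)(C)C(C)(C)C)C[C@@]3(C)[C@@H]2CC1 | intermediate
15 | target CNP0179324.1: (13S,17Z)-13,19-epoxycheilanth-17-en-6α-ol; 5α-H, 8β-CH3, 9α-H, 10β-CH3, 13β-CH3, 14α-H | C/C1=C/CO[C@@]2(C)CC[C@@H]3[C@@]4(C)CCCC(C)(C)[C@@H]4[C@@H](O)C[C@@]3(C)[C@@H]2CC1 | target

**Step count**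

Total: 8 steps. Longest linear sequence: 7 steps (1, 2, 3, 5, 6, 7, 8 from but-2-yn-1-ol); 5 steps from larixol.

**Steps most likely to fail**

Step 7 (proposed new method). Radical 12 may be reduced before it cyclises, which amounts to plain hydrogenation of the 8-methylene. Hydrogen-atom transfer may also engage the C17=C18 olefin. Radical 13 may escape by a transannular 1,5-hydrogen shift from C19, and attack on the wrong face of C14 is possible. The fallback uses known chemistry only; it sets out from 11 and comes back at 14. The doubly allylic C16 methylene of 11 is oxidised (CrO3·3,5-dimethylpyrazole, CH2Cl2, −20 °C) to the cross-conjugated oxocene dienone F1. In this compound both ring olefins are electron-poor and silent toward hydrogen-atom transfer, and C14 has become a Giese acceptor. Fe(acac)3/PhSiH3 in EtOH/(CH2OH)2 at 60 °C (reductive olefin coupling) should then close ring C by 6-exo attack of the C8 radical on C14, giving the tetracyclic C16 enone F2. The helper carbonyl is taken out through the C16 dithiolane F3 ((TMSSCH2)2, ZnI2, Et2O) and Raney Ni in EtOH, which should give 14.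

Step 5. The hindered tertiary alkoxide may act as a base on bromide 6 (1,4-elimination through the doubly allylic CH2) instead of substituting it. The fallback sets out from 3 and from 8 (as alkoxide 9) and comes back at 10. Iodide 3 is converted (CBr4, PPh3) into (Z)-1-bromo-3-iodobut-2-ene F4, a smaller allylic bromide without the base-sensitive CH2. Alkylation of 9 gives the 13-O-[(Z)-3-iodobut-2-enyl] ether F5. The allyl group is attached only afterwards by Stille coupling with 4 (PdCl2(MeCN)2, DMF), which should give 10.

Step 6. The eight-membered closure may lose to oligomerisation by cross metathesis, or to ring truncation (metathesis of the C13 vinyl group with the allylic C17=C18 olefin to a 2,5-dihydrofuran). The fallback closes ring D at the C16-carbinol oxidation level; it sets out from 8 and comes back at 14. The iodide F5 (made from 8 as in the fallback for step 5) is lithiated (t-BuLi, Et2O, −78 °C) to the vinyllithium F6. Addition to acrolein gives the C16 carbinol F7 (both C16 epimers). The free allylic hydroxyl accelerates metathesis at the adjacent vinyl group, so second-generation Grubbs catalyst should give the oxocene dienol F8. MnO2 then gives dienone F1, and the sequence continues through F2 and F3 to 14 as in the fallback for step 7.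

**Further compounds**

F1 | step 7 | cross-conjugated oxocene dienone (C16 ketone of 11) | C/C1=C/CO[C@@](C)(CC[C@@H]2[C@@]3(C)CCCC(C)(C)[C@@H]3[C@@H](O[Si](C)(C)C(C)(C)C)CC2=C)/C=C\C1=O
F2 | step 7 | tetracyclic C16 enone (16-oxo derivative of 14) | C/C1=C/CO[C@@]2(C)CC[C@@H]3[C@@]4(C)CCCC(C)(C)[C@@H]4[C@@H](O[Si](C)(C)C(C)(C)C)C[C@@]3(C)[C@@H]2CC1=O
F3 | step 7 | C16 dithiolane of F2 | C/C1=C/CO[C@@]2(C)CC[C@@H]3[C@@]4(C)CCCC(C)(C)[C@@H]4[C@@H](O[Si](C)(C)C(C)(C)C)C[C@@]3(C)[C@@H]2CC15SCCS5
F4 | step 5 | (Z)-1-bromo-3-iodobut-2-ene | C/C(I)=C/CBr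
F5 | step 5 | 6-O-TBS-13-O-[(Z)-3-iodobut-2-enyl]larixol | C=C[C@@](C)(OC/C=C(/C)I)CC[C@@H]1[C@@]2(C)CCCC(C)(C)[C@@H]2[C@@H](O[Si](C)(C)C(C)(C)C)CC1=C
F6 | step 6 | vinyllithium from F5 | C=C[C@@](C)(OC/C=C(/C)[Li])CC[C@@H]1[C@@]2(C)CCCC(C)(C)[C@@H]2[C@@H](O[Si](C)(C)C(C)(C)C)CC1=C
F7 | step 6 | C16 carbinol (acrolein adduct, C16 epimers) | C=C[C@@](C)(OC/C=C(/C)C(O)C=C)CC[C@@H]1[C@@]2(C)CCCC(C)(C)[C@@H]2[C@@H](O[Si](C)(C)C(C)(C)C)CC1=C
F8 | step 6 | oxocene dienol (16-hydroxy derivative of 11, C16 epimers) | C/C1=C/CO[C@@](C)(CC[C@@H]2[C@@]3(C)CCCC(C)(C)[C@@H]3[C@@H](O[Si](C)(C)C(C)(C)C)CC2=C)/C=C\C1O
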